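## Retrosynthetic overview (eudesmane numbering in this overview only)

1. The acrylic acid comes from allylic oxidation of a 7α-isopropenyl group; the 9β-ester comes from acylation of the equatorial C9 alcohol, which comes from thermodynamic reduction of a C9 ketone.
2. The C7–C11 bond is made by axial conjugate addition of an isopropenyl copper reagent to the Δ7-en-9-one, anti to the angular methyl.
3. Ring B is made by a one-carbon ring expansion (diazoalkane insertion with 1,2-shift of the CH2 carbon) of a trans-hydrindan-1-one; this is the key step. The C4 carbinol comes from Markovnikov radical hydration of the Δ3 olefin.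
4. Ring A is closed by ring-closing metathesis; its two olefin arms and the C5/C10 stereocentres come from an enantioselective conjugate addition/enolate alkylation on 2-methylcyclopentenone.
5. Ring order: cyclopentanone (bought) → ring A (metathesis) → ring B (five- to six-membered expansion).

Assumption: 4-iodobut-1-ene, isopropenylmagnesium bromide solution, (trimethylsilyl)diazomethane solution and (3S)-3-methylpentanoic acid are taken as commercially available.

## Route

Step 1
Reactants: 1 2-methylcyclopent-2-en-1-one; 2 isopropenylmagnesium bromide; 3 4-iodobut-1-ene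
Product: 5 (2S,3S)-2-(but-3-en-1-yl)-2-methyl-3-(prop-1-en-2-yl)cyclopentan-1-one, via magnesium enolate 4 (not isolated)
Conditions: Cu(OTf)2 (3 mol %), chiral hydroxyalkyl imidazolinium chloride as NHC precursor (4 mol %, e.g. 1-[1-hydroxy-3,3-dimethylbutan-2-yl]-3-mesityl-4,5-dihydroimidazolium chloride, antipode that gives 3S), 2 (1.3 equiv, slow addition), Et2O, −30 °C; then DMPU (5 equiv), 3 (3 equiv), −30 → 23 °C
Reagents that add atoms: none
Why: Proposed new method: a chiral NHC-bound alkenyl cuprate formed by transmetallation of 2 should π-complex enone 1, add oxidatively to give a trivalent copper β-cuprio enolate and eliminate reductively to set C3 (S) under ligand control; the resulting regiodefined magnesium enolate 4 is then C-alkylated by 3 on the face opposite the new isopropenyl group, which sets the quaternary C2 (S) trans to it. The closest known reaction type is the copper-catalysed asymmetric conjugate addition of alkyl Grignard reagents to 2-methylcycloalkenones with trapping of the magnesium enolate by allylic or benzylic halides; new here are the alkenyl Grignard partner and the unactivated homoallylic iodide, for which DMPU deaggregation of the enolate is proposed.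

Step 2
Reactants: 5 (2S,3S)-2-(but-3-en-1-yl)-2-methyl-3-(prop-1-en-2-yl)cyclopentan-1-one
Product: 6 (3aS,7aS)-4,7a-dimethyl-2,3,3a,6,7,7a-hexahydro-1H-inden-1-one
Conditions: second-generation Grubbs catalyst (H2IMes)(PCy3)Cl2Ru=CHPh (3 mol %), CH2Cl2 (0.01 mol/L), 40 °C
Reagents that add atoms: none
Why: Ring-closing metathesis of the trans-disposed isopropenyl and butenyl arms closes ring A as a trisubstituted cyclohexene with loss of ethene and touches no stereocentre.

Step 3
Reactants: 6 (3aS,7aS)-4,7a-dimethyl-2,3,3a,6,7,7a-hexahydro-1H-inden-1-one; 7 (trimethylsilyl)diazomethane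
Product: 9 (4aS,8aS)-5,8a-dimethyl-3,4,4a,7,8,8a-hexahydronaphthalen-1(2H)-one, via α-silyl ketone 8 (not isolated)
Conditions: Me3Al (1.2 equiv), 7 (1.3 equiv), CH2Cl2, −78 → −20 °C; then aqueous HCl (1 mol/L), THF, 23 °C
Reagents that add atoms: none
Why: Lewis-acid-promoted diazoalkane homologation (Tiffeneau–Demjanov-type 1,2-shift): the ring CH2 migrates in preference to the quaternary carbon, as in D-homoannulation of 17-keto steroids, so the carbonyl stays next to the angular methyl while ring B becomes six-membered; the bulky silyl group stops a second insertion and no stereocentre changes.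

Step 4
Reactants: 9 (4aS,8aS)-5,8a-dimethyl-3,4,4a,7,8,8a-hexahydronaphthalen-1(2H)-one
Product: 11 (4aR,5R,8aS)-5-hydroxy-5,8a-dimethyloctahydronaphthalen-1(2H)-one, via tertiary hydroperoxide 10 (not isolated)
Conditions: Co(acac)2 (20 mol %), PhSiH3 (2.5 equiv), O2 (1 atm), THF/i-PrOH, 23 °C; then PPh3
Reagents that add atoms: dioxygen, O=O
Why: Mukaiyama hydration (hydrogen-atom transfer from a cobalt hydride) gives the tertiary C5 radical, which O2 traps on the face opposite the 1,3-diaxial angular methyl, so the hydroxyl ends equatorial (5R), as in the analogous hydration of drimane 8-olefins; a minor C5 epimer would be removed by chromatography.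

Step 5
Reactants: 11 (4aR,5R,8aS)-5-hydroxy-5,8a-dimethyloctahydronaphthalen-1(2H)-one
Product: 12 (4aR,5R,8aS)-5-hydroxy-5,8a-dimethyl-4a,5,6,7,8,8a-hexahydronaphthalen-1(4H)-one
Conditions: IBX (1.8 equiv), DMSO/fluorobenzene, 65 °C
Reagents that add atoms: none
Why: IBX α,β-dehydrogenation of the ketone can only run toward C2–C3 because the other α-carbon is quaternary, and the tertiary alcohol is inert.

Step 6
Reactants: 12 (4aR,5R,8aS)-5-hydroxy-5,8a-dimethyl-4a,5,6,7,8,8a-hexahydronaphthalen-1(4H)-one; 2 isopropenylmagnesium bromide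
Product: 13 (3R,4aR,5R,8aS)-5-hydroxy-5,8a-dimethyl-3-(prop-1-en-2-yl)octahydronaphthalen-1(2H)-one
Conditions: CuBr·SMe2 (20 mol %), 2 (2.5 equiv), THF, −78 → −40 °C; aqueous NH4Cl
Reagents that add atoms: none
Why: Copper-catalysed Grignard conjugate addition proceeds by stereoelectronically favoured axial attack on the enone face opposite the angular methyl, which sets C3 (R) with the isopropenyl group axial and trans to that methyl; the first equivalent of 2 only deprotonates the tertiary alcohol.

Step 7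
Reactants: 13 (3R,4aR,5R,8aS)-5-hydroxy-5,8a-dimethyl-3-(prop-1-en-2-yl)octahydronaphthalen-1(2H)-one
Product: 14 (1S,3R,4aR,5R,8aS)-5,8a-dimethyl-3-(prop-1-en-2-yl)decahydronaphthalene-1,5-diol
Conditions: Li (8 equiv), liquid NH3/THF, t-BuOH (3 equiv), −78 → −33 °C; NH4Cl
Reagents that add atoms: none
Why: Dissolving-metal ketone reduction is thermodynamically controlled and gives the equatorial alcohol (1S), because the axial epimer would be syn-diaxial to the isopropenyl group; a kinetic hydride would be unselective here since both faces are hindered, and the isolated alkene survives.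

Step 8
Reactants: 14 (1S,3R,4aR,5R,8aS)-5,8a-dimethyl-3-(prop-1-en-2-yl)decahydronaphthalene-1,5-diol; 15 (3S)-3-methylpentanoic acid
Product: 16 (1S,3R,4aR,5R,8aS)-5-hydroxy-5,8a-dimethyl-3-(prop-1-en-2-yl)decahydronaphthalen-1-yl (3S)-3-methylpentanoate
Conditions: 15 (1.5 equiv), N,N'-dicyclohexylcarbodiimide (1.6 equiv), DMAP (0.3 equiv), CH2Cl2, 0 → 23 °C
Reagents that add atoms: none
Why: Steglich esterification acylates only the secondary hydroxyl, the tertiary alcohol being inert, and the acid has no α-stereocentre to epimerise.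

Step 9
Reactants: 16 (1S,3R,4aR,5R,8aS)-5-hydroxy-5,8a-dimethyl-3-(prop-1-en-2-yl)decahydronaphthalen-1-yl (3S)-3-methylpentanoate
Product: 18 (1S,3R,4aR,5R,8aS)-5-hydroxy-5,8a-dimethyl-3-(3-oxoprop-1-en-2-yl)decahydronaphthalen-1-yl (3S)-3-methylpentanoate, via allylic alcohol 17 (not isolated)
Conditions: SeO2 (0.5 equiv), t-BuOOH (3 equiv), CH2Cl2, 23 °C; then filtration, MnO2 (20 equiv), CH2Cl2, 23 °C
Reagents that add atoms: selenium dioxide, O=[Se]=O; tert-butyl hydroperoxide, CC(C)(C)OO
Why: Riley allylic oxidation (ene reaction then [2,3]-shift) hydroxylates the isopropenyl methyl, and MnO2 then converts the allylic alcohol 17 and any enal already present into the single enal 18.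

Step 10
Reactants: 18 (1S,3R,4aR,5R,8aS)-5-hydroxy-5,8a-dimethyl-3-(3-oxoprop-1-en-2-yl)decahydronaphthalen-1-yl (3S)-3-methylpentanoate
Product: 19 2-[(2R,4S,4aS,8R,8aR)-8-hydroxy-4a,8-dimethyl-4-{[(3S)-3-methylpentanoyl]oxy}decahydronaphthalen-2-yl]prop-2-enoic acid
Conditions: NaClO2, NaH2PO4, 2-methylbut-2-ene, t-BuOH/H2O, 0 → 23 °C
Reagents that add atoms: sodium chlorite, [Na+].[O-]Cl=O
Why: Pinnick oxidation converts the enal into the acrylic acid without touching the 1,1-disubstituted alkene, the ester or the tertiary alcohol.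

## Compound list

1 | 2-methylcyclopent-2-en-1-one | CC1=CCCC1=O | starting material
2 | isopropenylmagnesium bromide (prop-1-en-2-ylmagnesium bromide) | C=C(C)[Mg]Br | starting material
3 | 4-iodobut-1-ene | C=CCCI | starting material
4 | bromomagnesium (3S)-2-methyl-3-(prop-1-en-2-yl)cyclopent-1-en-1-olate | CC1=C(O[Mg]Br)CC[C@H]1C(C)=C | intermediate
5 | (2S,3S)-2-(but-3-en-1-yl)-2-methyl-3-(prop-1-en-2-yl)cyclopentan-1-one | C=CCC[C@]1(C)C(=O)CC[C@H]1C(C)=C | intermediate
6 | (3aS,7aS)-4,7a-dimethyl-2,3,3a,6,7,7a-hexahydro-1H-inden-1-one | CC1=CCC[C@]2(C)C(=O)CC[C@@H]12 | intermediate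
7 | (trimethylsilyl)diazomethane | C[Si](C)(C)C=[N+]=[N-] | starting material
8 | (4aS,8aS)-5,8a-dimethyl-2-(trimethylsilyl)-3,4,4a,7,8,8a-hexahydronaphthalen-1(2H)-one (C2 epimers) | CC1=CCC[C@]2(C)C(=O)C([Si](C)(C)C)CC[C@@H]12 | intermediate
9 | (4aS,8aS)-5,8a-dimethyl-3,4,4a,7,8,8a-hexahydronaphthalen-1(2H)-one | CC1=CCC[C@]2(C)C(=O)CCC[C@@H]12 | intermediate
10 | (4aR,5R,8aS)-5-hydroperoxy-5,8a-dimethyloctahydronaphthalen-1(2H)-one | C[C@@]1(OO)CCC[C@]2(C)C(=O)CCC[C@@H]12 | intermediate
11 | (4aR,5R,8aS)-5-hydroxy-5,8a-dimethyloctahydronaphthalen-1(2H)-one | C[C@@]1(O)CCC[C@]2(C)C(=O)CCC[C@@H]12 | intermediate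
12 | (4aR,5R,8aS)-5-hydroxy-5,8a-dimethyl-4a,5,6,7,8,8a-hexahydronaphthalen-1(4H)-one | C[C@@]1(O)CCC[C@]2(C)C(=O)C=CC[C@@H]12 | intermediate
13 | (3R,4aR,5R,8aS)-5-hydroxy-5,8a-dimethyl-3-(prop-1-en-2-yl)octahydronaphthalen-1(2H)-one | C=C(C)[C@H]1CC(=O)[C@@]2(C)CCC[C@@](C)(O)[C@@H]2C1 | intermediate
14 | (1S,3R,4aR,5R,8aS)-5,8a-dimethyl-3-(prop-1-en-2-yl)decahydronaphthalene-1,5-diol | C=C(C)[C@H]1C[C@H](O)[C@@]2(C)CCC[C@@](C)(O)[C@@H]2C1 | intermediate
15 | (3S)-3-methylpentanoic acid | CC[C@H](C)CC(=O)O | starting material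
16 | (1S,3R,4aR,5R,8aS)-5-hydroxy-5,8a-dimethyl-3-(prop-1-en-2-yl)decahydronaphthalen-1-yl (3S)-3-methylpentanoate | C=C(C)[C@H]1C[C@H](OC(=O)C[C@@H](C)CC)[C@@]2(C)CCC[C@@](C)(O)[C@@H]2C1 | intermediate
17 | (1S,3R,4aR,5R,8aS)-5-hydroxy-3-(3-hydroxyprop-1-en-2-yl)-5,8a-dimethyldecahydronaphthalen-1-yl (3S)-3-methylpentanoate | C=C(CO)[C@H]1C[C@H](OC(=O)C[C@@H](C)CC)[C@@]2(C)CCC[C@@](C)(O)[C@@H]2C1 | intermediate
18 | (1S,3R,4aR,5R,8aS)-5-hydroxy-5,8a-dimethyl-3-(3-oxoprop-1-en-2-yl)decahydronaphthalen-1-yl (3S)-3-methylpentanoate | C=C(C=O)[C@H]1C[C@H](OC(=O)C[C@@H](C)CC)[C@@]2(C)CCC[C@@](C)(O)[C@@H]2C1 | intermediate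
19 | 2-[(2R,4S,4aS,8R,8aR)-8-hydroxy-4a,8-dimethyl-4-{[(3S)-3-methylpentanoyl]oxy}decahydronaphthalen-2-yl]prop-2-enoic acid (CNP0471281.1) | C=C(C(=O)O)[C@H]1C[C@H](OC(=O)C[C@@H](C)CC)[C@@]2(C)CCC[C@@](C)(O)[C@@H]2C1 | target

## Step count and risks

Total step count: 10. Longest linear sequence: 10 steps (1 → 19).

The three steps most likely to fail:

Step 1 (the proposed new method). Alkenyl Grignard reagents transfer more slowly than alkyl ones in copper-catalysed asymmetric additions, so uncatalysed 1,2-addition and low ee are possible, and the magnesium enolate may alkylate sluggishly with an unactivated iodide. The fallback uses known chemistry, sets out from 1 and comes back at 6. Racemic CuBr·SMe2-catalysed addition of 2 to 1 with TMSCl trapping gives the silyl enol ether trimethyl{[(3S)-2-methyl-3-(prop-1-en-2-yl)cyclopent-1-en-1-yl]oxy}silane F1 in a 1:1 mixture with its mirror image trimethyl{[(3R)-2-methyl-3-(prop-1-en-2-yl)cyclopent-1-en-1-yl]oxy}silane F2. MeLi in THF releases the lithium enolate, which is alkylated with 3 in THF/HMPA to give 5 together with its enantiomer (2R,3R)-2-(but-3-en-1-yl)-2-methyl-3-(prop-1-en-2-yl)cyclopentan-1-one F3. Ring-closing metathesis under the conditions of step 2 gives 6 together with (3aR,7aR)-4,7a-dimethyl-2,3,3a,6,7,7a-hexahydro-1H-inden-1-one F4, and preparative chromatography on a chiral stationary phase separates 6 from its enantiomer.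

Step 3. The neopentyl ketone may react slowly, and any migration of the quaternary carbon would place the carbonyl in the wrong position. The fallback sets out from 6 and comes back at 9, with the regiochemistry fixed by the only possible enol ether. LDA/TMSCl gives the silyl enol ether trimethyl{[(3aS,7aS)-4,7a-dimethyl-3a,6,7,7a-tetrahydro-3H-inden-1-yl]oxy}silane F5. Et2Zn/CH2I2 cyclopropanates the electron-rich enol ether double bond to give the siloxycyclopropane (1,2-methylene adduct of F5, siloxy group on the ring-fusion carbon of the cyclopropane) F6. FeCl3 in DMF opens the internal cyclopropane bond by the radical Ito–Saegusa ring expansion to give the β-chloro ketone (4aS,8aS)-3-chloro-5,8a-dimethyl-3,4,4a,7,8,8a-hexahydronaphthalen-1(2H)-one F7. Bu3SnH/AIBN then removes the chlorine to give 9.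

Step 9. The selenium ene reaction can also abstract the ring methine hydrogen next to the isopropenyl group, giving a tertiary allylic alcohol and a low yield. The fallback sets out from 16 and comes back at 18. Ene-type chlorination with Ca(OCl)2 and solid CO2 in CH2Cl2/H2O at 0 °C, which removes a methyl hydrogen selectively on isopropenyl groups, gives the allylic chloride (1S,3R,4aR,5R,8aS)-3-(3-chloroprop-1-en-2-yl)-5-hydroxy-5,8a-dimethyldecahydronaphthalen-1-yl (3S)-3-methylpentanoate F8. Trimethylamine N-oxide in DMSO (Ganem oxidation) converts F8 into enal 18.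

Further compounds
F1 | step 1 | trimethyl{[(3S)-2-methyl-3-(prop-1-en-2-yl)cyclopent-1-en-1-yl]oxy}silane | CC1=C(O[Si](C)(C)C)CC[C@H]1C(C)=C
F2 | step 1 | trimethyl{[(3R)-2-methyl-3-(prop-1-en-2-yl)cyclopent-1-en-1-yl]oxy}silane | CC1=C(O[Si](C)(C)C)CC[C@@H]1C(C)=C
F3 | step 1 | (2R,3R)-2-(but-3-en-1-yl)-2-methyl-3-(prop-1-en-2-yl)cyclopentan-1-one | C=CCC[C@@]1(C)C(=O)CC[C@@H]1C(C)=C
F4 | step 1 | (3aR,7aR)-4,7a-dimethyl-2,3,3a,6,7,7a-hexahydro-1H-inden-1-one | CC1=CCC[C@@]2(C)C(=O)CC[C@H]12
F5 | step 3 | trimethyl{[(3aS,7aS)-4,7a-dimethyl-3a,6,7,7a-tetrahydro-3H-inden-1-yl]oxy}silane | CC1=CCC[C@]2(C)C(O[Si](C)(C)C)=CC[C@@H]12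
F6 | step 3 | siloxycyclopropane: 1,2-methylene adduct of F5 with the trimethylsiloxy group on the cyclopropane ring-fusion carbon (new centres not assigned) | CC1=CCC[C@]2(C)C3(O[Si](C)(C)C)CC3C[C@@H]12
F7 | step 3 | (4aS,8aS)-3-chloro-5,8a-dimethyl-3,4,4a,7,8,8a-hexahydronaphthalen-1(2H)-one (C3 epimers) | CC1=CCC[C@]2(C)C(=O)CC(Cl)C[C@@H]12
F8 | step 9 | (1S,3R,4aR,5R,8aS)-3-(3-chloroprop-1-en-2-yl)-5-hydroxy-5,8a-dimethyldecahydronaphthalen-1-yl (3S)-3-methylpentanoate | C=C(CCl)[C@H]1C[C@H](OC(=O)C[C@@H](C)CC)[C@@]2(C)CCC[C@@](C)(O)[C@@H]2C1
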